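The constant I start from is a time constant τ: in a first-order flask the share of the charge turned to target by time t is one minus exp(−t/τ), and τ is the same for every charge. Here I test whether it is.

| flask | starting material | time |
|---|---|---|
| west | 0.100 M |  |
| north | 0.0400 M |  |
| east | 0.200 M |  |
| north-west | 0.650 M | 4.9 h |

| run | time / h | [target] / M |
|---|---|---|
| west run | 0.18 | 2 × 10⁻⁴ |
| west run | 0.53 | 0.0100 |
| west run | 1.0 | 0.0169 |
| west run | 1.6 | 0.0276 |
| west run | 2.3 | 0.0342 |
| west run | 3.1 | 0.0422 |
| west run | 4.0 | 0.0480 |
| west run | 4.9 | 0.0530 |
| north run | 0.18 | 0.0014 |
| north run | 0.53 | 0.0056 |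
| north run | 1.0 | 0.0067 |
| north run | 1.6 | 0.0122 |
| north run | 2.3 | 0.0147 |
| north run | 3.1 | 0.0199 |
| north run | 4.0 | 0.0232 |
| north run | 4.9 | 0.0238 |
| east run | 0.18 | 0.0057 |
| east run | 0.53 | 0.0163 |
| east run | 1.0 | 0.0336 |
| east run | 1.6 | 0.0501 |
| east run | 2.3 | 0.0630 |
| east run | 3.1 | 0.0764 |
| east run | 4.0 | 0.0854 |
| east run | 4.9 | 0.0920 |

(readings scatter by 0.001 M)

- Overall: starting material -> target.
- Constant volume, constant temperature.
- An order is taken over about fifteen percent of the charge, up and down.

1. how the opening rate goes with [starting material] round the charge of the west run: the exponent of the rate at two percent of starting material gone to target (one fixed amount of target, the same in the runs compared)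
2. target in the north-west run at 4.9 h, as a share of the starting material charged

At 4.9 h the west run reads 53.0 % of its charge as target and the east run 46.0 %. That gives τ = 6.49 h for the west run and 7.95 h for the east run, so τ is not constant. What I freeze instead is its growth with charge. The clock order (apparent order) is one minus the slope of ln τ against ln charge, which gives 0.707.

The second way uses the opening readings. The west run reads 0.0100 M at 0.53 h, and the east run reaches that amount at 0.322 h by interpolation between its readings. The order from that time ratio is 0.719. I leave the north run out of this count because that amount is a quarter of its charge.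

The two orders agree and rest on different readings. The scatter is 10.0 % of the opening amount but 1.89 % of the late one, so I commit to the clock order. Frozen up to the north-west charge, it gives τ = 11.2 h and 35.3 % of the charge as target.

The forecast differs from my reckoning: it gives an order of 0.87 and 31 %, arguing “Saturation alone would do the opposite, so target must inhibit”.

The flask gives an order of 0.75 and 30.1 % of the charge as target in the north-west run. The steps behind the readings are these:

starting material ⇌ intermediate (0.9432 h⁻¹, 5.940 h⁻¹); intermediate → target (2.178 h⁻¹); 2 starting material → homo dimer (2.048 L mol⁻¹ h⁻¹); starting material + target → 2 target (2.452 L mol⁻¹ h⁻¹) With the same amount of target made, the east run goes 1.6 times as fast as the west run. The north-west result means τ = 13.7 h, so the clock order between the east and north-west charges is 0.539, lower than my frozen 0.707. Carried to the north run, 0.707 takes the west run's rate of 0.018 M h⁻¹ down to 9.24 mM h⁻¹, and the north run's rate at that same amount of target is 0.0082 M h⁻¹.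

The earlier runs and the new flask are calculated from invented constants, noise included.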